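**Strategy**

The benzylic CH2 of the oxepine (ring B) is the only atom between the arene carbon ortho to the ether oxygen (ring A) and bornane C6, and C6 is α to C5. Both bonds to this carbon are therefore cut, which leaves formaldehyde, an aryl bornyl ether and a C5 ketone. In step 8 the ketone is methylenated at C6, its only enolisable position because C4 is a bridgehead, and the exocyclic enone is then closed onto the arene, which forms C6–CH2 and CH2–aryl, ring B and the C6 stereocentre. The precursor is the 2-endo 4-bromo-3,5-dimethoxyphenyl ether of bornan-5-one; the bromine blocks the para carbon and later becomes the isovaleryl group.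

Key step: step 8

Remark: electrophilic substitution of the cyclised di-O-methyl arene is expected to favour the carbon next to the ring oxygen (para to a coplanar methoxy group, flanked by a tied-back ether), which must become C–CHO; the isovaleryl group is therefore brought in through a bromine placed para to the ether oxygen from the start, and this bromine is a spectator in the key step.

Locants: bornane numbering is used for the terpene (C1 methyl-bearing bridgehead, C2 oxygen-bearing carbon, C4 bridgehead CH, C7 gem-dimethyl bridge). The benzene carbons are called Ar-1 (bonded to the ether oxygen) to Ar-6; after ring closure Ar-2 carries the benzylic CH2.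

**Route**

Step 1
Reactants: 1 (+)-borneol
Product: 2 (+)-bornyl acetate
Conditions: Ac2O, pyridine, DMAP (cat.), CH2Cl2, rt
Reagents that add atoms: acetic anhydride CC(=O)OC(C)=O
Why: DMAP-catalysed O-acylation (esterification) touches only the O–H bond, so the 2-endo configuration of 1 is retained, and the acetoxy group deactivates C2–H and C3–H for the oxidation that follows.

Step 2
Reactants: 2 (+)-bornyl acetate
Product: 3 2-endo-acetoxybornan-5-one
Conditions: CrO3, AcOH–Ac2O, rt → 60 °C
Reagents that add atoms: chromium trioxide O=[Cr](=O)=O
Why: Chromic acid oxidation of an unactivated methylene, long known for bornyl esters, should select C5 because it is the CH2 farthest from the electron-withdrawing acetoxy group while C6 is shielded by the C1 methyl and the C4–H bridgehead cannot support a planar intermediate; the minor 6-oxo isomer is to be removed by chromatography.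

Step 3
Reactants: 3 2-endo-acetoxybornan-5-one
Product: 4 2-endo-acetoxy-5,5-(ethylenedioxy)bornane
Conditions: ethylene glycol, p-TsOH (cat.), benzene, reflux, Dean–Stark
Reagents that add atoms: ethylene glycol OCCO
Why: Acid-catalysed dioxolane formation with azeotropic removal of water should proceed at the C5 carbonyl, which is less hindered than that of camphor, and the ketal masks the enolisable ketone from the basic coupling in step 6.

Step 4
Reactants: 4 2-endo-acetoxy-5,5-(ethylenedioxy)bornane
Product: 5 5,5-(ethylenedioxy)bornan-2-endo-ol
Conditions: KOH, MeOH–H2O, reflux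
Reagents that add atoms: none
Why: Ester saponification by acyl–oxygen cleavage frees the 2-endo alcohol with retention at C2 and leaves the base-stable ketal untouched.

Step 5
Reactants: 6 2-bromo-1,3-dimethoxybenzene
Product: 8 2-bromo-5-iodo-1,3-dimethoxybenzene, via pinacol boronate 7 (not isolated)
Conditions: [Ir(OMe)(cod)]2 (1.5 mol %), 4,4'-di-tert-butyl-2,2'-bipyridine (3 mol %), B2pin2, THF, 80 °C; then CuI (10 mol %), 1,10-phenanthroline, KI, MeOH–H2O, air, 80 °C
Reagents that add atoms: potassium iodide [K+].[I-]
Why: Sterically controlled Ir-catalysed C–H borylation should occur only at C5, the one C–H with no ortho substituent, and the Cu-catalysed aerobic iododeboronation in the same flask replaces boron by iodine at the ipso carbon while the C–Br bond is inert to both catalysts.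

Step 6
Reactants: 5 5,5-(ethylenedioxy)bornan-2-endo-ol; 8 2-bromo-5-iodo-1,3-dimethoxybenzene
Product: 9 2-endo-(4-bromo-3,5-dimethoxyphenoxy)-5,5-(ethylenedioxy)bornane
Conditions: CuI (10 mol %), 3,4,7,8-tetramethyl-1,10-phenanthroline (20 mol %), Cs2CO3, toluene, 110 °C
Reagents that add atoms: none
Why: Ullmann-type Cu-catalysed C–O coupling of a secondary alkoxide with an aryl iodide forms the O–aryl bond without touching the C2–O bond, so the endo configuration is retained, and oxidative addition should select the unhindered C–I over the C–Br bond that lies between two methoxy groups.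

Step 7
Reactants: 9 2-endo-(4-bromo-3,5-dimethoxyphenoxy)-5,5-(ethylenedioxy)bornane
Product: 10 2-endo-(4-bromo-3,5-dimethoxyphenoxy)bornan-5-one
Conditions: 1 M HCl, THF, rt
Reagents that add atoms: water O
Why: Acid-catalysed ketal hydrolysis in dilute aqueous acid regenerates the C5 ketone under conditions too mild to ionise the secondary alkyl aryl ether.

Step 8
Reactants: 10 2-endo-(4-bromo-3,5-dimethoxyphenoxy)bornan-5-one
Product: 15 bromo di-O-methyl tetracyclic 5-ketone (oxepine closed; 6-endo), via lithium enolate 11 (not isolated), via Mannich base 12 (not isolated), via trimethylammonium iodide 13 (not isolated), via 6-methylene enone 14 (not isolated)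
Conditions: LDA, THF, −78 °C; CH2=NMe2+ I−, −78 °C → rt; MeI, rt; aq NaHCO3–CH2Cl2, rt → 40 °C; then Sc(OTf)3 (10 mol %), MeCN–CH2Cl2 (0.01 M), 0 °C → rt
Reagents that add atoms: dimethyl(methylidene)ammonium iodide C=[N+](C)C.[I-]
Why: LDA removes the single type of α-hydrogen of 10 at C6 (C4, the other α-carbon, is a bridgehead), enolate 11 is aminomethylated by the iminium salt, and N-methylation followed by E1cB loss of trimethylamine gives the 6-methylene-5-ketone 14; Sc(OTf)3 then activates the enone, the arene carbon ortho to the ether oxygen adds to the terminal CH2, and the resulting scandium enolate is protonated. The closest known reaction types are the Mannich α-methylenation of ketone enolates and the Lewis-acid-catalysed intramolecular Friedel–Crafts conjugate addition of alkoxyarenes to enones. The oxepine (ring B) closes in the 7-endo-trig mode, since both alkene carbons end up in the new ring; the endo lobe of the exocyclic CH2 points towards the 2-endo aryloxy group, so the reacting carbons can meet without strain. The new stereocentre C6 is set under thermodynamic control: it remains enolisable next to C5, and only the 6-endo (cis-bridged) epimer lets an ortho-phenylene span the C2 oxygen and the C6 CH2, so protonation from the exo face is the only productive outcome. The step needs site selectivity on the arene and chemoselectivity for C6 over aromatic aminomethylation: the two ortho carbons are equivalent, the para carbon carries bromine and could not reach C6 in any case, the bond to C6 is made at −78 °C through the enolate before any acid is present, and high dilution with a mild catalytic Lewis acid should suppress dimerisation and cleavage of the bornyl ether.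

Step 9
Reactants: 15 bromo di-O-methyl tetracyclic 5-ketone
Product: 17 bromo di-O-methyl tetracycle (CH2 at C5), via hydrazone 16 (not isolated)
Conditions: N2H4·H2O, KOH, diethylene glycol, 130 °C, then 200 °C
Reagents that add atoms: none
Why: Wolff–Kishner reduction (Huang-Minlon procedure) converts C5=O into CH2 by way of the hydrazone; C6 may epimerise in hot base but only the 6-endo epimer can hold the oxepine, and the aryl bromide, the methyl ethers and the aryl ether are inert to KOH and hydrazine.

Step 10
Reactants: 17 bromo di-O-methyl tetracycle; 18 N-methoxy-N,3-dimethylbutanamide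
Product: 20 isovaleryl di-O-methyl tetracycle, via aryllithium 19 (not isolated)
Conditions: n-BuLi, THF, −78 °C; then 18, −78 → 0 °C; 1 M HCl
Reagents that add atoms: none
Why: Bromine–lithium exchange at −78 °C gives an aryllithium stabilised by its two ortho methoxy groups, and its addition to the Weinreb amide stops at the chelated tetrahedral adduct, which releases the ketone only on acidic work-up, so the isovaleryl group is placed para to the ring oxygen without any regiochemical choice.

Step 11
Reactants: 20 isovaleryl di-O-methyl tetracycle
Product: 21 isovaleryl dihydroxy tetracycle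
Conditions: NaSEt (excess), DMF, 130 °C; then 1 M HCl
Reagents that add atoms: none
Why: Thiolate O-demethylation is an SN2 displacement at methyl carbon that is assisted by the ortho ketone as an electron sink for each departing phenoxide, whereas C2 of the bornane is a neopentyl-type secondary carbon that thiolate cannot attack, so the ring ether should survive where boron trihalides might ionise it.

Step 12
Reactants: 21 isovaleryl dihydroxy tetracycle
Product: 22 target CNP0246493.1
Conditions: Cl2CHOMe, TiCl4, CH2Cl2, −20 → 0 °C; then ice-cold 1 M HCl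
Reagents that add atoms: dichloromethyl methyl ether COC(Cl)Cl; water O
Why: Rieche formylation of the titanium phenoxide can only take place at the single unsubstituted aromatic carbon, which is ortho to a phenol oxygen and to the ring oxygen, and hydrolysis of the α-chloro ether on work-up delivers the aldehyde and thereby the target.

**Compound list**

1 | (+)-borneol, (1R,2S,4R)-1,7,7-trimethylbicyclo[2.2.1]heptan-2-ol (2-endo OH) | O[C@H]1C[C@H]2CC[C@]1(C)C2(C)C | starting material
2 | (+)-bornyl acetate, (1R,2S,4R)-2-endo-acetoxybornane | CC(=O)O[C@H]1C[C@H]2CC[C@]1(C)C2(C)C | intermediate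
3 | (1R,2S,4R)-2-endo-acetoxybornan-5-one | CC(=O)O[C@H]1C[C@H]2C(=O)C[C@]1(C)C2(C)C | intermediate
4 | (1R,2S,4R)-2-endo-acetoxy-5,5-(ethylenedioxy)bornane (spiro-1,3-dioxolane at C5) | CC(=O)O[C@H]1C[C@H]2C3(OCCO3)C[C@]1(C)C2(C)C | intermediate
5 | (1R,2S,4R)-5,5-(ethylenedioxy)bornan-2-endo-ol | O[C@H]1C[C@H]2C3(OCCO3)C[C@]1(C)C2(C)C | intermediate
6 | 2-bromo-1,3-dimethoxybenzene | COc1cccc(OC)c1Br | starting material
7 | 2-(4-bromo-3,5-dimethoxyphenyl)-4,4,5,5-tetramethyl-1,3,2-dioxaborolane | COc1cc(B2OC(C)(C)C(C)(C)O2)cc(OC)c1Br | intermediate
8 | 2-bromo-5-iodo-1,3-dimethoxybenzene | COc1cc(I)cc(OC)c1Br | intermediate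
9 | (1R,2S,4R)-2-endo-(4-bromo-3,5-dimethoxyphenoxy)-5,5-(ethylenedioxy)bornane | COc1cc(O[C@H]2C[C@H]3C4(OCCO4)C[C@]2(C)C3(C)C)cc(OC)c1Br | intermediate
10 | (1R,2S,4R)-2-endo-(4-bromo-3,5-dimethoxyphenoxy)bornan-5-one | COc1cc(O[C@H]2C[C@H]3C(=O)C[C@]2(C)C3(C)C)cc(OC)c1Br | intermediate
11 | lithium enolate of 10 (C5(OLi)=C6; C1, C2 and C4 as in 10) | COc1cc(O[C@H]2C[C@H]3C(O[Li])=C[C@]2(C)C3(C)C)cc(OC)c1Br | intermediate
12 | 6-(dimethylaminomethyl) derivative of 10 (6-exo expected, of no consequence; C1, C2 and C4 as in 10) | COc1cc(O[C@H]2C[C@H]3C(=O)[C@H](CN(C)C)[C@]2(C)C3(C)C)cc(OC)c1Br | intermediate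
13 | N-methyl quaternary ammonium iodide of 12 (CH2NMe3+ I− at C6) | COc1cc(O[C@H]2C[C@H]3C(=O)[C@H](C[N+](C)(C)C)[C@]2(C)C3(C)C)cc(OC)c1Br.[I-] | intermediate
14 | 2-endo-(4-bromo-3,5-dimethoxyphenoxy)-6-methylenebornan-5-one (C1, C2 and C4 as in 10) | COc1cc(O[C@H]2C[C@H]3C(=O)C(=C)[C@]2(C)C3(C)C)cc(OC)c1Br | intermediate
15 | (1R,2S,4R,6S)-bornan-5-one whose 2-endo O and 6-endo CH2 are bonded to the adjacent benzene carbons Ar-1 and Ar-2 (oxepine, ring B); OMe at Ar-3 and Ar-5, Br at Ar-4, H at Ar-6 | Brc1c(OC)cc2c(c1OC)C[C@@H]1C(=O)[C@@H]3C[C@H](O2)[C@@]1(C)C3(C)C | intermediate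
16 | C5 hydrazone of 15 (C=N–NH2, geometry not defined) | Brc1c(OC)cc2c(c1OC)C[C@@H]1C(=NN)[C@@H]3C[C@H](O2)[C@@]1(C)C3(C)C | intermediate
17 | 5-deoxo analogue of 15 (CH2 at C5; 1R,2S,4R,6S); OMe at Ar-3 and Ar-5, Br at Ar-4 | Brc1c(OC)cc2c(c1OC)C[C@@H]1C[C@@H]3C[C@H](O2)[C@@]1(C)C3(C)C | intermediate
18 | N-methoxy-N,3-dimethylbutanamide (Weinreb amide of isovaleric acid) | CC(C)CC(=O)N(C)OC | starting material
19 | Ar-4 lithio analogue of 17 | [Li]c1c(OC)cc2c(c1OC)C[C@@H]1C[C@@H]3C[C@H](O2)[C@@]1(C)C3(C)C | intermediate
20 | Ar-4 (3-methylbutanoyl) analogue of 17; OMe at Ar-3 and Ar-5, H at Ar-6 (1R,2S,4R,6S) | CC(C)CC(=O)c1c(OC)cc2c(c1OC)C[C@@H]1C[C@@H]3C[C@H](O2)[C@@]1(C)C3(C)C | intermediate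
21 | Ar-3,Ar-5 diol corresponding to 20 (1R,2S,4R,6S) | CC(C)CC(=O)c1c(O)cc2c(c1O)C[C@@H]1C[C@@H]3C[C@H](O2)[C@@]1(C)C3(C)C | intermediate
22 | CNP0246493.1: Ar-6 formyl derivative of 21; OH at Ar-3 and Ar-5, 3-methylbutanoyl at Ar-4 (bornane locants 1R,2S,4R,6S; O at C2 endo, CH2 at C6 endo) | CC(C)CC(=O)c1c(O)c(C=O)c2c(c1O)C[C@@H]1C[C@@H]3C[C@H](O2)[C@@]1(C)C3(C)C | target

**Step count**

Total: 12 steps. Longest linear sequence: 11 steps (1 → 22 through steps 1–4 and 6–12); step 5 is a one-step side branch.

**Steps most likely to fail**

1. Step 8. Aminomethylation of the hindered enolate next to the quaternary C1 may be incomplete, or intermolecular arene alkylation may outrun closure of the seven-membered ring. The fallback makes the aryl–carbon bond first and the C6–carbon bond second, with the linchpin at the formyl oxidation level. It sets out from 9: Vilsmeier–Haack formylation (POCl3, DMF, 0 °C → rt, then 1 M HCl, which also removes the dioxolane) at one of the two equivalent carbons ortho to the bornyl oxygen should give 2-endo-(4-bromo-2-formyl-3,5-dimethoxyphenoxy)bornan-5-one F1. LiHMDS in THF at −78 °C then forms the C6 enolate, which adds intramolecularly to the aryl aldehyde to give the tetracyclic β-hydroxy ketone F2 (6-endo, carbinol centre either way). Ionic hydrogenation (Et3SiH, TFA, CH2Cl2, 0 °C) removes the alkoxy-activated benzylic hydroxyl and comes back to the route at 15.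

2. Step 6. Transfer of the hindered secondary alkoxide to copper may be slow, so that reductive loss of iodine from 8 dominates. The fallback is a metal-free arylation with a diaryliodonium salt and sets out from 8 and 5. Oxidation of 8 with mCPBA and TsOH·H2O in MeCN followed by 1,3,5-trimethoxybenzene should give (4-bromo-3,5-dimethoxyphenyl)(2,4,6-trimethoxyphenyl)iodonium tosylate F3. The sodium alkoxide of 5 (NaH, toluene, rt → 50 °C) should then attack the less electron-rich aryl group by ligand coupling at iodine, and the route is rejoined at 9.

3. Step 11. The second demethylation may stall once the first phenoxide has formed and deactivated the ring. The fallback reverses the order of the last two operations and uses chelation-controlled Lewis-acid cleavage; it sets out from 20. Rieche formylation (Cl2CHOMe, TiCl4, CH2Cl2, −78 → 0 °C) at the only free aromatic carbon should give the Ar-6 formyl di-O-methyl ether F4, in which each methoxy group is ortho to a carbonyl group of its own. BCl3 in CH2Cl2 (−78 → 0 °C) should then cleave both methyl ethers through six-membered boron chelates at low temperature, and the route is rejoined at 22.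

**Further compounds**

F1 | step 8 | (1R,2S,4R)-2-endo-(4-bromo-2-formyl-3,5-dimethoxyphenoxy)bornan-5-one | COc1cc(O[C@H]2C[C@H]3C(=O)C[C@]2(C)C3(C)C)c(C=O)c(OC)c1Br
F2 | step 8 | benzylic hydroxy derivative of 15 (OH on the CH between Ar-2 and C6; 6-endo; carbinol configuration not defined) | Brc1c(OC)cc2c(c1OC)C(O)[C@@H]1C(=O)[C@@H]3C[C@H](O2)[C@@]1(C)C3(C)C
F3 | step 6 | (4-bromo-3,5-dimethoxyphenyl)(2,4,6-trimethoxyphenyl)iodonium 4-methylbenzenesulfonate | COc1cc([I+]c2c(OC)cc(OC)cc2OC)cc(OC)c1Br.Cc1ccc(cc1)S(=O)(=O)[O-]
F4 | step 11 | Ar-6 formyl derivative of 20 (di-O-methyl ether of the target) | CC(C)CC(=O)c1c(OC)c(C=O)c2c(c1OC)C[C@@H]1C[C@@H]3C[C@H](O2)[C@@]1(C)C3(C)C
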